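**Retrosynthetic overview**

1. Dehydroglyasperin D comes from its 2',4'-dipivalate. Base-labile groups are chosen because the free 2'-OH next to the C3=C4 bond does not tolerate acid.
2. Ring C (O1–C2–C3=C4–C4a–C8a) is cut to the aryne of ring A (C4a≡C8a) and the 2-arylacrolein O=CH–C(Ar)=CH2. A (2+2) addition of the C=O bond to the aryne makes C4–C4a and O1–C8a; benzoxete opening and oxa-6π closure then move O1 from C4 to C2.
3. Enabling feature: the C5 methoxy group of ring A sits next to C4a, and the O1-bearing C8a is meta to it. This is the polarity of a 3-methoxyaryne, so oxygen goes to C8a and carbon to C4a. In addition, O1–C2–C3=C4 fused to ring A is the valence isomer of a vinyl o-quinone methide.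
4. The aryne precursor (an o-silylaryl triflate) comes from 1,3-dimethoxybenzene by C2 lithiation/prenylation, meta C–H borylation/oxidation, carbamate-directed ortho-silylation and triflation.
5. The enal comes from 4-bromoresorcinol by pivaloylation, Suzuki–Miyaura isopropenylation and Riley oxidation. Rings A and B are bought as benzenes; ring C is the only ring made (step 9), by way of a transient four-membered ring.

Key step: step 9

Remark: the target has no stereocentre and its C3=C4 bond is fixed by ring C, so no descriptor is needed. Chromene numbering (O1, C2, C3, C4, C4a, C5 to C8, C8a; ring B primed) is used throughout, and prenyl means 3-methylbut-2-en-1-yl.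

**Step 1**
Reactants: 1 1,3-dimethoxybenzene; 2 prenyl bromide
Product: 4 1,3-dimethoxy-2-prenylbenzene, via 2-lithio-1,3-dimethoxybenzene 3 (not isolated)
Conditions: n-BuLi, THF, 0 °C to rt; then 2, -78 °C to rt
Reagents that add atoms: n-butyllithium [Li]CCCC (lithium of 3 only)
Why: Directed ortho-metalation: both methoxy groups direct n-BuLi to the C–H between them, and the aryllithium displaces the primary allylic bromide (SN2 alkylation), which places the prenyl group between the future C5 and C7 methoxy groups.

**Step 2**
Reactants: 4 1,3-dimethoxy-2-prenylbenzene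
Product: 6 3,5-dimethoxy-4-prenylphenol, via aryl pinacol boronate 5 (not isolated)
Conditions: [Ir(OMe)(cod)]2 (1.5 mol %), dtbpy (3 mol %), B2pin2 (1.0 equiv), THF, 80 °C; then 30 % aq H2O2, aq NaOH, THF, 0 °C
Reagents that add atoms: bis(pinacolato)diboron CC1(C)OB(OC1(C)C)B1OC(C)(C)C(C)(C)O1 (boryl group of 5 only); hydrogen peroxide OO (oxygen of 6)
Why: Iridium-catalysed aromatic C–H borylation is governed by sterics and can only reach the single C–H of 4 without an ortho substituent (meta to both methoxy groups, the future C8a), while the trisubstituted prenyl alkene is too hindered to compete and is inert to the nucleophilic basic peroxide that oxidises the C–B bond by 1,2-aryl shift.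

**Step 3**
Reactants: 6 3,5-dimethoxy-4-prenylphenol
Product: 7 3,5-dimethoxy-4-prenylphenyl N-isopropylcarbamate
Conditions: i-PrNCO, Et3N (0.2 equiv), CH2Cl2, rt
Reagents that add atoms: isopropyl isocyanate CC(C)N=C=O
Why: Amine-catalysed addition of the phenol O–H to the isocyanate (carbamoylation) installs a strong directing group that can later be removed by base alone.

**Step 4**
Reactants: 7 3,5-dimethoxy-4-prenylphenyl N-isopropylcarbamate
Product: 11 3,5-dimethoxy-4-prenyl-2-(trimethylsilyl)phenyl N-isopropylcarbamate, via N-TBS carbamate 8 (not isolated), via ortho-lithiated N-TBS carbamate 9 (not isolated), via N-TBS C-TMS carbamate 10 (not isolated)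
Conditions: TBSOTf, TMEDA, Et2O, 0 °C to rt; n-BuLi, TMEDA, -78 °C; TMSCl, -78 °C to rt; sat. aq NH4Cl
Reagents that add atoms: tert-butyldimethylsilyl triflate CC(C)(C)[Si](C)(C)OS(=O)(=O)C(F)(F)F (silyl group of 8 to 10 only); n-butyllithium [Li]CCCC (lithium of 9 only); chlorotrimethylsilane C[Si](C)(C)Cl
Why: Carbamate-directed ortho-metalation: transient N-silylation masks the N–H, the two remaining ring C–H bonds are equivalent by symmetry and each lies between the carbamate and a methoxy group, so complex-induced deprotonation at -78 °C should outrun removal of the benzylic-allylic protons, TMSCl traps the aryllithium, and the labile N–Si bond is lost on the near-neutral aqueous work-up.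

**Step 5**
Reactants: 11 3,5-dimethoxy-4-prenyl-2-(trimethylsilyl)phenyl N-isopropylcarbamate
Product: 13 3,5-dimethoxy-4-prenyl-2-(trimethylsilyl)phenyl triflate, via 2-silylphenol 12 (not isolated)
Conditions: DBU, Et2NH, MeCN, 40 °C; then PhNTf2, rt
Reagents that add atoms: N-phenylbis(trifluoromethanesulfonimide) O=S(=O)(N(c1ccccc1)S(=O)(=O)C(F)(F)F)C(F)(F)F
Why: E1cB cleavage of the secondary carbamate by DBU (the isocyanate is scavenged by Et2NH as a urea) frees the phenoxide, which is O-sulfonylated in the same flask by PhNTf2, so the acid-sensitive electron-rich aryl–silicon bond never meets acid.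

**Step 6**
Reactants: 14 4-bromoresorcinol
Product: 15 4-bromo-1,3-phenylene dipivalate
Conditions: PivCl (2.3 equiv), Et3N, DMAP (cat.), CH2Cl2, 0 °C to rt
Reagents that add atoms: pivaloyl chloride CC(C)(C)C(=O)Cl
Why: DMAP-catalysed O-acylation of both phenols gives esters that are inert to fluoride and to arynes and can be removed at the end without acid.

**Step 7**
Reactants: 15 4-bromo-1,3-phenylene dipivalate; 16 isopropenylboronic acid pinacol ester
Product: 17 4-(prop-1-en-2-yl)-1,3-phenylene dipivalate
Conditions: Pd(dppf)Cl2 (3 mol %), K3PO4, 1,4-dioxane/H2O 20:1, 80 °C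
Reagents that add atoms: none
Why: Suzuki–Miyaura coupling takes place at the C–Br bond only, because aryl pivalates do not undergo oxidative addition to zerovalent palladium and survive phosphate base at low water content.

**Step 8**
Reactants: 17 4-(prop-1-en-2-yl)-1,3-phenylene dipivalate
Product: 19 2-[2,4-bis(pivaloyloxy)phenyl]prop-2-enal, via allylic alcohol 18 (not isolated)
Conditions: SeO2 (1.5 equiv), BHT (cat.), 1,4-dioxane, 90 °C; product kept cold and used at once
Reagents that add atoms: selenium dioxide O=[Se]=O
Why: Riley oxidation: ene reaction of SeO2 at the only allylic C–H position followed by 2,3-sigmatropic shift gives the allylic alcohol, which the excess reagent oxidises further to the conjugated aldehyde.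

**Step 9**
Reactants: 13 3,5-dimethoxy-4-prenyl-2-(trimethylsilyl)phenyl triflate; 19 2-[2,4-bis(pivaloyloxy)phenyl]prop-2-enal
Product: 23 dehydroglyasperin D 2',4'-dipivalate, via aryne 20 (not isolated), via benzoxete 21 (not isolated), via o-quinone methide 22 (not isolated)
Conditions: CsF (3 equiv), 19 (2 equiv), BHT (cat.), 4 Å MS, MeCN, 25 to 40 °C, 13 added over 4 h by syringe pump
Reagents that add atoms: none
Why: Fluoride removes the silyl group of 13 and triflate leaves, giving 3,5-dimethoxy-4-prenylbenzyne 20, whose C5 methoxy group (next to C4a) distorts and polarises the triple bond so that the carbonyl oxygen of 19 attacks the more linear, more electrophilic C8a while charge builds up at C4a, ortho to the inductively withdrawing oxygen; collapse of that aryl anion on the oxocarbenium carbon sets O1–C8a and C4–C4a and gives benzoxete 21 (formal (2+2) cycloaddition of an aryne to a C=O bond). Strain-driven retro-4π opening of the four-membered ring breaks the old C4–O bond to give the vinyl o-quinone methide 22, and a rearomatising thermal disrotatory oxa-6π electrocyclisation (O1 onto the terminal CH2, which becomes C2) closes ring C, the only ring that remains. The closest known reaction types are the annulation of arynes with α,β-unsaturated aldehydes to 2H-chromenes and the insertion of 3-methoxyarynes into the C=O bond of formamides, which follows the same regiochemical sense. No stereocentre survives, since C4 of 21 is transient and 23 is achiral; the Z geometry of the exocyclic C4a=C4 bond needed for closure (vinyl group syn to the carbonyl) is favoured because the other side is blocked by the C5 methoxy group. The step needs C=O addition over C=C addition or a styrene-type Diels–Alder reaction (the ortho pivaloyloxy group twists ring B out of conjugation and both esters make it electron-poor), trapping by 19 over ene reaction with prenyl groups or attack of a second aryne (slow addition of 13 into excess 19), and protecting groups inert to fluoride (pivalates, not silyl ethers).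

**Step 10**
Reactants: 23 dehydroglyasperin D 2',4'-dipivalate
Product: 24 dehydroglyasperin D
Conditions: K2CO3 (3 equiv), degassed MeOH/THF, 0 °C to rt, Ar; aq NH4Cl work-up
Reagents that add atoms: none
Why: Carbonate-promoted transesterification (methanolysis) cleaves the two activated aryl esters, while the methyl ethers, the prenyl group and the acid-sensitive 2'-hydroxyisoflav-3-ene unit are untouched under oxygen-free basic conditions.

**Compound list**

| No. | Name | SMILES | Role |
|---|---|---|---|
| 1 | 1,3-dimethoxybenzene | COc1cccc(OC)c1 | starting material |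
| 2 | prenyl bromide (1-bromo-3-methylbut-2-ene) | CC(C)=CCBr | starting material |
| 3 | 2-lithio-1,3-dimethoxybenzene | COc1cccc(OC)c1[Li] | intermediate |
| 4 | 1,3-dimethoxy-2-prenylbenzene | COc1cccc(OC)c1CC=C(C)C | intermediate |
| 5 | 2-(3,5-dimethoxy-4-prenylphenyl)-4,4,5,5-tetramethyl-1,3,2-dioxaborolane | COc1cc(B2OC(C)(C)C(C)(C)O2)cc(OC)c1CC=C(C)C | intermediate |
| 6 | 3,5-dimethoxy-4-prenylphenol | COc1cc(O)cc(OC)c1CC=C(C)C | intermediate |
| 7 | 3,5-dimethoxy-4-prenylphenyl N-isopropylcarbamate | COc1cc(OC(=O)NC(C)C)cc(OC)c1CC=C(C)C | intermediate |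
| 8 | 3,5-dimethoxy-4-prenylphenyl N-(tert-butyldimethylsilyl)-N-isopropylcarbamate | COc1cc(OC(=O)N(C(C)C)[Si](C)(C)C(C)(C)C)cc(OC)c1CC=C(C)C | intermediate |
| 9 | 2-lithio derivative of 8 | COc1cc(OC(=O)N(C(C)C)[Si](C)(C)C(C)(C)C)c([Li])c(OC)c1CC=C(C)C | intermediate |
| 10 | 2-(trimethylsilyl) derivative of 8 | COc1cc(OC(=O)N(C(C)C)[Si](C)(C)C(C)(C)C)c([Si](C)(C)C)c(OC)c1CC=C(C)C | intermediate |
| 11 | 3,5-dimethoxy-4-prenyl-2-(trimethylsilyl)phenyl N-isopropylcarbamate | COc1cc(OC(=O)NC(C)C)c([Si](C)(C)C)c(OC)c1CC=C(C)C | intermediate |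
| 12 | 3,5-dimethoxy-4-prenyl-2-(trimethylsilyl)phenol | COc1cc(O)c([Si](C)(C)C)c(OC)c1CC=C(C)C | intermediate |
| 13 | 3,5-dimethoxy-4-prenyl-2-(trimethylsilyl)phenyl trifluoromethanesulfonate | COc1cc(OS(=O)(=O)C(F)(F)F)c([Si](C)(C)C)c(OC)c1CC=C(C)C | intermediate |
| 14 | 4-bromoresorcinol | Oc1ccc(Br)c(O)c1 | starting material |
| 15 | 4-bromo-1,3-phenylene bis(2,2-dimethylpropanoate) | CC(C)(C)C(=O)Oc1ccc(Br)c(OC(=O)C(C)(C)C)c1 | intermediate |
| 16 | isopropenylboronic acid pinacol ester | CC(=C)B1OC(C)(C)C(C)(C)O1 | starting material |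
| 17 | 4-(prop-1-en-2-yl)-1,3-phenylene bis(2,2-dimethylpropanoate) | CC(=C)c1ccc(OC(=O)C(C)(C)C)cc1OC(=O)C(C)(C)C | intermediate |
| 18 | 4-(3-hydroxyprop-1-en-2-yl)-1,3-phenylene bis(2,2-dimethylpropanoate) | OCC(=C)c1ccc(OC(=O)C(C)(C)C)cc1OC(=O)C(C)(C)C | intermediate |
| 19 | 2-[2,4-bis(pivaloyloxy)phenyl]prop-2-enal | O=CC(=C)c1ccc(OC(=O)C(C)(C)C)cc1OC(=O)C(C)(C)C | intermediate |
| 20 | 3,5-dimethoxy-4-prenylbenzyne (1,2-didehydrobenzene) | COC1=CC#CC(OC)=C1CC=C(C)C | intermediate |
| 21 | 2-{1-[2,4-bis(pivaloyloxy)phenyl]vinyl}-3,5-dimethoxy-4-prenyl-2H-benzoxete (racemic, transient) | COc1cc2OC(C(=C)c3ccc(OC(=O)C(C)(C)C)cc3OC(=O)C(C)(C)C)c2c(OC)c1CC=C(C)C | intermediate |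
| 22 | (Z)-vinyl o-quinone methide: 6-{2-[2,4-bis(pivaloyloxy)phenyl]allylidene}-3,5-dimethoxy-4-prenylcyclohexa-2,4-dien-1-one | C=C(c1ccc(OC(=O)C(C)(C)C)cc1OC(=O)C(C)(C)C)/C=C1\C(=O)C=C(OC)C(CC=C(C)C)=C1OC | intermediate |
| 23 | 4-(5,7-dimethoxy-6-prenyl-2H-chromen-3-yl)-1,3-phenylene bis(2,2-dimethylpropanoate) | COc1cc2c(c(OC)c1CC=C(C)C)C=C(c1ccc(OC(=O)C(C)(C)C)cc1OC(=O)C(C)(C)C)CO2 | intermediate |
| 24 | dehydroglyasperin D, 4-(5,7-dimethoxy-6-prenyl-2H-chromen-3-yl)benzene-1,3-diol | COc1cc2c(c(OC)c1CC=C(C)C)C=C(c1ccc(O)cc1O)CO2 | target |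

**Step count**

- Total step count: 10.
- Longest linear sequence: 7 (steps 1 to 5, 9, 10).

**Steps most likely to fail**

**Step 9.**
- The aryne may add to the styrene-type diene (the C=CH2 bond plus ring B) in a Diels–Alder sense.
- The zwitterion may close through the β-carbon, so that the ring double bond ends up in the wrong place.
- Aryne may be lost in ene reactions with prenyl groups.
- The enal may oligomerise under fluoride before it is trapped.
- Fallback: the polarity of ring A is inverted, with a phenol nucleophile in place of the aryne. It sets out from phenol 6 and enal 19 and comes back at 23. Compounds 6, 19 and PhB(OH)2 are heated with AcOH in toluene under Dean–Stark conditions. Boron-templated ortho-hydroxyalkylation at one of the two equivalent free ring positions should give the 2-phenyl-4H-1,3,2-benzodioxaborinine F1. On further heating this fragments to the same o-quinone methide 22, which closes to 23.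

**Step 4.**
- The base may deprotonate the doubly activated benzylic-allylic CH2.
- The carbamoyl group may migrate from oxygen to carbon on warming.
- The electron-rich aryl–silicon bond may be lost by protonation during work-up.
- Fallback: halogen–lithium exchange replaces C–H deprotonation. It sets out from phenol 6 and comes back at 13.
  - Low-temperature bromination with NBS (CH2Cl2, -78 °C) of the very electron-rich ring should give 2-bromo-3,5-dimethoxy-4-prenylphenol F2.
  - HMDS (neat, 70 °C) should give its trimethylsilyl ether F3.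
  - n-BuLi (THF, -78 °C) triggers bromine–lithium exchange and retro-Brook O-to-C silyl migration to the lithium salt of 12.
  - This salt is trapped in the same flask with Tf2O to give 13.

**Step 8.**
- The oxidation may stall at the alcohol stage or over-oxidise.
- The sensitive enal may dimerise or oligomerise at the temperature needed.
- Fallback: the aldehyde is built first and the methylene carbon is added last. It sets out from bromide 15 and comes back at 19.
  - Suzuki–Miyaura coupling of 15 with (E)-2-(2-ethoxyvinyl)-4,4,5,5-tetramethyl-1,3,2-dioxaborolane (Pd(dppf)Cl2, K3PO4) should give the aryl enol ether F4.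
  - Dilute HCl in THF should hydrolyse it to the arylacetaldehyde F5.
  - Mannich-type α-methylenation with aqueous formaldehyde (pyrrolidine and propionic acid, 10 mol % each, i-PrOH, 45 °C) should give 19 under mild conditions.

**Further compounds**
F1 | step 9 | 4-{1-[2,4-bis(pivaloyloxy)phenyl]vinyl}-5,7-dimethoxy-2-phenyl-6-prenyl-4H-1,3,2-benzodioxaborinine (racemic) | COc1cc2OB(c3ccccc3)OC(C(=C)c3ccc(OC(=O)C(C)(C)C)cc3OC(=O)C(C)(C)C)c2c(OC)c1CC=C(C)C
F2 | step 4 | 2-bromo-3,5-dimethoxy-4-prenylphenol | COc1cc(O)c(Br)c(OC)c1CC=C(C)C
F3 | step 4 | (2-bromo-3,5-dimethoxy-4-prenylphenoxy)trimethylsilane | COc1cc(O[Si](C)(C)C)c(Br)c(OC)c1CC=C(C)C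
F4 | step 8 | 4-[(E)-2-ethoxyvinyl]-1,3-phenylene bis(2,2-dimethylpropanoate) | CCO/C=C/c1ccc(OC(=O)C(C)(C)C)cc1OC(=O)C(C)(C)C
F5 | step 8 | 4-(2-oxoethyl)-1,3-phenylene bis(2,2-dimethylpropanoate) | O=CCc1ccc(OC(=O)C(C)(C)C)cc1OC(=O)C(C)(C)C
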